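At the time of reading, 10 min, I first ask whether these flasks are still working.

| flask | substrate | partner | temperature | remark | time |
|---|---|---|---|---|---|
| eta | 1.4 M | 0.95 equiv | 29 °C | run made earlier |  |
| gamma | 2.2 M | 0.95 equiv | 37 °C | run made earlier |  |
| beta | 1 M | 0.47 equiv | 29 °C | run made earlier |  |
| Friday's | 1.0 M | 0.950 equiv | 25 °C |  | 10 min |
| Tuesday's | 1.0 M | 0.950 equiv | 40 °C |  | 10 min |
| Thursday's | 1.0 M | 0.950 equiv |  | at 25 °C until 8.0 min, from then on at 40 °C | 10 min |

| run | time / min | double product / % | substrate / % |
|---|---|---|---|
| eta | 0.500 | 34 | 48 |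
| eta | 1.50 | 39 | 43 |
| eta | 3.00 | 38 | 45 |
| eta | 4.00 | 36 | 45 |
| eta | 6.00 | 37 | 46 |
| eta | 8.00 | 38 | 44 |
| eta | 10.0 | 40 | 43 |
| gamma | 0.667 | 39 | 45 |
| gamma | 1.50 | 42 | 45 |
| gamma | 2.00 | 39 | 44 |
| gamma | 3.00 | 40 | 46 |
| gamma | 4.00 | 40 | 43 |
| gamma | 6.00 | 41 | 46 |
| beta | 0.833 | 15 | 68 |
| beta | 1.50 | 13 | 69 |
| beta | 3.00 | 16 | 69 |
| beta | 5.00 | 14 | 66 |
| beta | 10.0 | 14 | 67 |

(readings scatter by 1.5 percentage points)

- a reading or a percentage of double product counts all its forms, free or not

* the flask with the highest amount of double product, in percent of the substrate charged ("all alike" if they lie within 1.5 percentage points) (Friday's / Tuesday's / Thursday's / all alike)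
* final double product, as a percentage of the substrate charged, in Friday's
* final double product, as a percentage of the substrate charged, in Tuesday's
* final double product, as a percentage of the substrate charged, in Thursday's

In the eta run, double product reads 39% at 1.50 min and 40% at 10.0 min, a rise smaller than the scatter of 1.5 percentage points. So why does it stop? From 1.50 min on, eta averages 38.0% double product and 44.3% substrate. Each substrate lost takes one partner, and each double product takes a second, so the partner used in eta comes to 93.7% of the substrate charged, which is 98.6% of its charge of 0.95 equiv. Partner is the limiting reagent.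

Does Thursday's warming matter, then? The eta plateau starts well before the change at 8.0 min, so I expect Thursday's to match Friday's.

How much double product does a charge of partner buy? I define the yield per equivalent, double product as a fraction of the substrate charged divided by the equivalents of partner charged 0.400. In eta it reads 0.400. Beta, at the same temperature, averages 14.4% and reads 0.306, lower at the smaller charge. Gamma averages 40.2% and reads 0.423. With eta's value I reckon 38.0% for Friday's and Thursday's. With gamma's, the warmest run, I reckon 40.2% for Tuesday's. That lead is narrow against the margin of 1.5 points.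

The forecast names Tuesday's, with 37.7% (36.2% to 39%) for Friday's, 40.5% (39% to 42%) for Tuesday's and 37.7% (36.2% to 39.2%) for Thursday's: “so warming changes nothing and it equals Friday's”.

The flasks give 38.4% for Friday's, 39.0% for Tuesday's and 38.3% for Thursday's, so the answer is all alike. Tuesday's leads Friday's by 0.60 points, less than the margin, where the forecast had 2.8 points. The yield per equivalent comes to 0.404 in Friday's and 0.411 in Tuesday's. Rest is not complete: at 100 min, double product stands at 37.8% in Friday's, 36.0% in Tuesday's and 35.3% in Thursday's, while over-reaction product reaches 0.660%, 3.47% and 3.19%.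

    substrate + partner → single product + released group (k = 0.0480 M⁻¹ s⁻¹, Ea = 41.0 kJ mol⁻¹)
    crystals ⇌ double product, rate k2*(cs2 - [double product]) while solid is left; crystals form when [double product] > cs2 (solubility = 22.0 mM, k = 0.130 s⁻¹)
    partner + single product → double product + released group (k = 0.140 M⁻¹ s⁻¹, Ea = 48.0 kJ mol⁻¹)
    partner + double product ⇌ triple product + released group (K = 0.610, k = 0.00780 M⁻¹ s⁻¹, Ea = 66.0 kJ mol⁻¹, ΔH = −12.0 kJ mol⁻¹)
    double product → over-reaction product (k = 4.90 × 10⁻⁵ s⁻¹, Ea = 86.0 kJ mol⁻¹)
    (constants at 25 °C)

A neighbour flask, like Thursday's but with 0.570 equiv of partner, lies between beta and eta in its charge, so interpolating on the charge gives a yield per equivalent of 0.326 and 18.6% double product. The computed flask gives 18.7%.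

(The runs stem from a simulated flask for an exercise.)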